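Two questions stand here, the target at the end of each flask and how it moves across them, and one concentration answers both.

| setting | north-east | north-west | south-west | delta | alpha | gamma |
|---|---|---|---|---|---|---|
| substrate | 0.40 M | 0.40 M | 0.40 M | 0.40 M | 0.40 M | 0.40 M |
| coupling partner | 5 equiv | 5 equiv | 5 equiv | 5.00 equiv | 5.00 equiv | 5.00 equiv |
| free catalyst | 1.1 mol% | 2.1 mol% | 3.5 mol% | 1 mol% | 2 mol% | 4 mol% |
| impurity | 2 mM | 2 mM | 2 mM | 2.0 mM | 2.0 mM | 2.0 mM |
| remark | run made earlier | run made earlier | run made earlier |  |  |  |
| time |  |  |  | 6.0 min | 6.0 min | 6.0 min |

| run | time / min | target / % | substrate / % |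
|---|---|---|---|
| north-east | 0.417 | 3.6 | 95.6 |
| north-east | 1.00 | 9.2 | 90.0 |
| north-east | 2.00 | 16.9 | 81.3 |
| north-east | 3.00 | 23.9 | 71.9 |
| north-west | 0.833 | 19.3 | 78.6 |
| north-west | 1.50 | 29.7 | 63.6 |
| north-west | 2.50 | 42.3 | 44.5 |
| north-west | 3.00 | 46.0 | 35.9 |
| south-west | 0.250 | 10.6 | 87.1 |
| south-west | 0.500 | 20.8 | 76.1 |
| south-west | 1.33 | 41.3 | 44.1 |
| south-west | 3.00 | 45.2 | 8.0 |

(readings scatter by 0.5 percentage points)

- amount of target at the end, in percent of the substrate charged for delta, alpha, gamma, in this order
- how that number moves from the first to the last of them (hardly changes / falls all the way / falls, then rises / rises all the way / rises, then falls)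

- steps under discussion: free catalyst + impurity -> spent catalyst; catalyst intermediate A -> catalyst intermediate B; catalyst intermediate D -> free catalyst + target; coupling partner + catalyst intermediate B -> catalyst intermediate C; substrate + free catalyst <-> catalyst intermediate A; catalyst intermediate C -> catalyst intermediate D; target + free catalyst <-> isomer of the product + free catalyst
- "hardly changes" means that all values lie within two and a half points (for a concentration: within two and a half percent of the largest)

South-west holds 12.0 mM of working catalyst, meaning free catalyst charged minus impurity charged, and north-east holds 2.40 mM. You can test this on the first readings. South-west makes target 4.61 times as fast as north-east, while the catalyst charges stand at 3.18 to one and the working catalysts at 5.00 to one. So I take the rate as first order in working catalyst. Every flask here is charged with the same 5.00 equiv of coupling partner, so these readings test no order in it. A flask's matched time is then its time multiplied by its working catalyst and divided by south-west's.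

Which given number must be known well? Suppose the impurity were off by 0.200 mM. Delta, with 2.00 mM, would shift by 10.0%, and gamma, with 14.0 mM, by 1.43%. On north-west's slope, delta's target would move about 2.4 percentage points, so delta needs this number. Alpha barely does, since north-west and south-west at 3.00 min read 46.0% and 45.2% despite their different working catalysts. Gamma depends instead on how far target passes into isomer.

Now the numbers. Delta's matched time on north-west's clock is 1.87 min, and a straight line between the readings around it gives me 34.4%. Alpha's matched time is 3.00 min, so I read south-west's 45.2%. Gamma's 7.00 min lies beyond every reading. There south-west's remainder, isomer with bound forms, is 46.8%, already above its target, so I commit to no figure for gamma, only to a value below alpha.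

The forecast gave 37%, 45.5% and 27%, rises, then falls, on the ground that “All steps scale with active catalyst, so catalyst × time sets the outcome.”

The flasks give 35.7%, 44.8% and 35.8%: rises, then falls.

    free catalyst + impurity → spent catalyst (k = 543 M⁻¹ s⁻¹)
    catalyst intermediate A → catalyst intermediate B (k = 0.590 s⁻¹)
    catalyst intermediate D → free catalyst + target (k = 4.72 s⁻¹)
    coupling partner + catalyst intermediate B → catalyst intermediate C (k = 2.31 M⁻¹ s⁻¹)
    substrate + free catalyst ⇌ catalyst intermediate A (K = 5.41 M⁻¹, k = 5.22 M⁻¹ s⁻¹)
    catalyst intermediate C → catalyst intermediate D (k = 2.73 s⁻¹)
    target + free catalyst ⇌ isomer of the product + free catalyst, rate k7*[free catalyst]*[target] forward; the back reaction follows from the equilibrium constant (K = 1.80, k = 1.38 M⁻¹ s⁻¹)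

Gamma's fall comes from the step between target and isomer of the product: without it, both ways, gamma's target is >99.9% instead of 35.8%. Gamma's 14.0 mM of working catalyst puts its end at a matched 7.00 min, with substrate at 0.0400%, target at 35.8% and isomer at 64.1%, and a tenfold time leaves that target unmoved. Delta, with 2.00 mM, reaches a matched 10.0 min after 60.0 min, and there it holds target 35.7% beside isomer 64.3%.

(The earlier runs and the new flask stem from a simulated flask with made-up constants; scatter was added.)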